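**Retrosynthetic overview**

1. The dienone (filicinic) ring is numbered C1 (C=O), C2 (propanoyl-bearing), C3 (C–OH), C4 (CMe2), C5 (C–OH), C6 (bridge-bearing). It is cut at C1–C2 and C4–C5: a [3+3] double C-acylation of the dinucleophile C2–C3–C4 (a regiodefined silyloxydiene equivalent of 2-methylheptane-3,5-dione) by the malonyl unit C1–C6–C5, which already carries the bridge CH2 and the chromene.
2. Enabling feature: C1, C3 and C5 of this ring are all at the carbonyl level and C4 is quaternary, so the ring is a non-aromatisable cyclic β-triketone (malonyl plus β-diketone). The bridge CH2 on dienone C6 sits on chromene C6 between two phenolic oxygens, so one malonyl carbonyl can be held as a six-membered aryl lactone through the chromene C5 oxygen.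
3. This lactone ring is not in the target. It masks one phenol, activates the second acyl group for the ring closure, and is cleaved by that closure, which sets the phenol free.
4. Ring order: benzene ring (bought) → 2H-pyran ring of the chromene (step 1) → temporary lactone ring (step 2) → dienone ring with loss of the lactone ring (step 7, the last step).
5. The malonyl lactone comes from the chromene, formaldehyde and Meldrum's acid (steps 2 and 3); the diene comes from 2-methylpropanoyl chloride, but-1-yne and 2-(trimethylsilyl)ethanol (steps 4 to 6).

Key step: step 7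

Remark: the target is achiral and is drawn as the dienol tautomer; compounds 9 to 11, 19 and 20 have one stereocentre (the malonyl carbon), are racemic and lose it in step 7, so no configuration is written.
Remark: the lactone of 9 is taken to close through the chromene C5 oxygen (the phenol not hydrogen-bonded to the ketone); closure through the C7 oxygen would give an isomer that steps 3 and 7 carry to the same product.

**Route**

Step 1
Reactants: 1 flopropione [1-(2,4,6-trihydroxyphenyl)propan-1-one]; 2 3-methylbut-2-enal
Product: 4 1-(5,7-dihydroxy-2,2-dimethyl-2H-chromen-8-yl)propan-1-one, via quinone methide 3 (not isolated)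
Conditions: pyridine, 110 °C; chromatography
Reagents that add atoms: none
Why: Pyridine-promoted Knoevenagel-type condensation of the enal at a free ring carbon should give the ortho-quinone methide 3, whose oxa-6π electrocyclisation through the oxygen next to the acyl group closes the 2H-pyran (known chromenylation of acylphloroglucinols); the isomer closed through the para oxygen is the expected side product and is removed by chromatography, and no stereocentre is formed.

Step 2
Reactants: 4 1-(5,7-dihydroxy-2,2-dimethyl-2H-chromen-8-yl)propan-1-one; 5 Meldrum's acid (2,2-dimethyl-1,3-dioxane-4,6-dione); 6 formaldehyde (used as paraformaldehyde)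
Product: 9 5-hydroxy-8,8-dimethyl-2-oxo-6-propanoyl-3,4-dihydro-2H,8H-pyrano[2,3-f]chromene-3-carboxylic acid (racemic), via methylidene Meldrum's acid 7 (not isolated), via benzyl Meldrum's acid 8 (not isolated)
Conditions: L-proline (10 mol %), MeCN, 25 °C; then 60 °C
Reagents that add atoms: none
Why: Knoevenagel condensation should give methylidene Meldrum's acid 7, the only free arene carbon (chromene C6, activated by two ortho oxygens) adds to it in a Friedel–Crafts/Michael sense (Yonemitsu-type three-component condensation), and on warming the non-chelated C5 phenol opens the dioxanedione ring with loss of acetone to the six-membered lactone acid below the temperature of decarboxylation; the new stereocentre is racemic and is erased in step 7.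

Step 3
Reactants: 9 5-hydroxy-8,8-dimethyl-2-oxo-6-propanoyl-3,4-dihydro-2H,8H-pyrano[2,3-f]chromene-3-carboxylic acid
Product: 11 8,8-dimethyl-2-oxo-6-propanoyl-5-(trimethylsilyloxy)-3,4-dihydro-2H,8H-pyrano[2,3-f]chromene-3-carbonyl chloride (racemic, used crude), via bis-silyl derivative 10 (not isolated)
Conditions: BSA (2.1 equiv), CH2Cl2, 25 °C, evaporate; then (COCl)2 (1.1 equiv), DMF (cat.), CH2Cl2, 0 to 25 °C
Reagents that add atoms: N,O-bis(trimethylsilyl)acetamide CC(=N[Si](C)(C)C)O[Si](C)(C)C; oxalyl chloride O=C(Cl)C(=O)Cl
Why: Silylation masks the chelated phenol and turns the acid into its trimethylsilyl ester, which oxalyl chloride with catalytic DMF converts into the acid chloride without release of HCl (known silyl ester to acid chloride exchange), so the chromene alkene, the aryl lactone and the aryl ketone should be untouched.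

Step 4
Reactants: 12 2-methylpropanoyl chloride; 13 but-1-yne
Product: 14 2-methylhept-4-yn-3-one
Conditions: PdCl2(PPh3)2 (2 mol %), CuI (4 mol %), Et3N (1.2 equiv), THF, 0 to 25 °C
Reagents that add atoms: none
Why: Acyl Sonogashira coupling of an acid chloride with a terminal alkyne gives the ynone in one step, and the alkyne fixes which carbon will later carry the enol oxygen of the propanoyl side.

Step 5
Reactants: 14 2-methylhept-4-yn-3-one; 15 2-(trimethylsilyl)ethanol
Product: 16 (4E)-2-methyl-5-[2-(trimethylsilyl)ethoxy]hept-4-en-3-one
Conditions: NaH (5 mol %), THF, 0 to 25 °C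
Reagents that add atoms: none
Why: Alkoxide-catalysed oxa-Michael addition of an alcohol to an ynone places the oxygen only on the ethyl-bearing carbon and should give the E enol ether as the thermodynamic isomer (the geometry has no consequence later).

Step 6
Reactants: 16 (4E)-2-methyl-5-[2-(trimethylsilyl)ethoxy]hept-4-en-3-one
Product: 18 (4E)-2-methyl-5-[2-(trimethylsilyl)ethoxy]-3-(trimethylsilyloxy)hepta-2,4-diene, via lithium dienolate 17 (not isolated)
Conditions: LiN(iPr)2 (1.1 equiv), THF, −78 °C; Me3SiCl (1.3 equiv), −78 to 0 °C; non-aqueous work-up
Reagents that add atoms: chlorotrimethylsilane C[Si](C)(C)Cl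
Why: Kinetic deprotonation of a β-alkoxy enone by the lithium amide occurs at the α′ carbon (here the isopropyl methine), as in the preparation of Danishefsky-type 2-silyloxydienes, and O-silylation traps the cross-conjugated dienolate as the tetrasubstituted silyl enol ether.

Step 7
Reactants: 11 8,8-dimethyl-2-oxo-6-propanoyl-5-(trimethylsilyloxy)-3,4-dihydro-2H,8H-pyrano[2,3-f]chromene-3-carbonyl chloride; 18 (4E)-2-methyl-5-[2-(trimethylsilyl)ethoxy]-3-(trimethylsilyloxy)hepta-2,4-diene
Product: 21 3,5-dihydroxy-6-[(5,7-dihydroxy-2,2-dimethyl-8-propanoyl-2H-chromen-6-yl)methyl]-4,4-dimethyl-2-propanoylcyclohexa-2,5-dien-1-one (CNP0277188.0), via keto lactone 19 (not isolated), via diketone lactone 20 (not isolated)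
Conditions: ZnCl2 (0.1 equiv), CH2Cl2, −40 to 0 °C; then anhydrous Bu4NF (4 equiv), THF, 0 to 40 °C; 1 M HCl work-up
Reagents that add atoms: none
Why: Proposed new method: under ZnCl2 catalysis the acid chloride 11 should C-acylate the silyl enol ether terminus (the CMe2 carbon) of 18 to give 19 (Mukaiyama-type acylation, as known for Danishefsky-type dienes and 1,3-bis(silyloxy)dienes with acid chlorides), then fluoride removes the aryl silyl ether and fragments the 2-(trimethylsilyl)ethyl enol ether (loss of ethene and Me3SiF) to the β-diketonate of 20, whose central carbon attacks the aryl lactone carbonyl and expels the phenoxide (Dieckmann-type Claisen condensation). The closest known reaction types are the Effenberger cyclisation of enol ethers with malonyl dichloride to cyclic β-triketones and the biomimetic Claisen cyclisation of polyketo esters to acylphloroglucinols; new is the mixed malonyl donor (acid chloride plus aryl lactone) and the fluoride-triggered second acylation. The dienone ring closes in the 6-(enolexo)-exo-trig mode and the temporary lactone ring is opened in the same event; no stereocentre is formed and the racemic centre of 11 ends as an sp2 enol carbon. The step needs C-acylation through the isopropyl-derived carbon and not through the ethyl CH2, which is secured because only that carbon is a silyl enol ether while the propanoyl side is locked as an enol ether; should the acid chloride acylate the central diene carbon first, fluoride would unveil the enolate at the CMe2 carbon and the same ring would close. C- over O-acylation in the closure is secured thermodynamically, since the triketonate of the product ring is the most stable anion in the system and O-acylated enol lactones are shuttled to it through acyl fluoride or aryl ester exchange. The quaternary CMe2 carbon prevents aromatisation, so the competing aldol closure stays reversible and the Claisen closure is the only irreversible exit.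

**Compound list**

1 | flopropione, 1-(2,4,6-trihydroxyphenyl)propan-1-one | CCC(=O)c1c(O)cc(O)cc1O | starting material
2 | 3-methylbut-2-enal | CC(C)=CC=O | starting material
3 | (6Z)-3,5-dihydroxy-6-(3-methylbut-2-en-1-ylidene)-2-propanoylcyclohexa-2,4-dien-1-one (ortho-quinone methide, not isolated) | CCC(=O)C1=C(O)C=C(O)/C(=C/C=C(C)C)C1=O | intermediate
4 | 1-(5,7-dihydroxy-2,2-dimethyl-2H-chromen-8-yl)propan-1-one | CCC(=O)c1c(O)cc(O)c2C=CC(C)(C)Oc12 | intermediate
5 | Meldrum's acid, 2,2-dimethyl-1,3-dioxane-4,6-dione | CC1(C)OC(=O)CC(=O)O1 | starting material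
6 | formaldehyde (as paraformaldehyde) | C=O | starting material
7 | 2,2-dimethyl-5-methylidene-1,3-dioxane-4,6-dione (not isolated) | C=C1C(=O)OC(C)(C)OC1=O | intermediate
8 | 5-[(5,7-dihydroxy-2,2-dimethyl-8-propanoyl-2H-chromen-6-yl)methyl]-2,2-dimethyl-1,3-dioxane-4,6-dione (not isolated) | CCC(=O)c1c(O)c(CC2C(=O)OC(C)(C)OC2=O)c(O)c2C=CC(C)(C)Oc12 | intermediate
9 | 5-hydroxy-8,8-dimethyl-2-oxo-6-propanoyl-3,4-dihydro-2H,8H-pyrano[2,3-f]chromene-3-carboxylic acid (racemic) | OC(=O)C1Cc2c(O)c(C(=O)CC)c3OC(C)(C)C=Cc3c2OC1=O | intermediate
10 | trimethylsilyl 8,8-dimethyl-2-oxo-6-propanoyl-5-(trimethylsilyloxy)-3,4-dihydro-2H,8H-pyrano[2,3-f]chromene-3-carboxylate (racemic, not isolated) | C[Si](C)(C)OC(=O)C1Cc2c(O[Si](C)(C)C)c(C(=O)CC)c3OC(C)(C)C=Cc3c2OC1=O | intermediate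
11 | 8,8-dimethyl-2-oxo-6-propanoyl-5-(trimethylsilyloxy)-3,4-dihydro-2H,8H-pyrano[2,3-f]chromene-3-carbonyl chloride (racemic) | ClC(=O)C1Cc2c(O[Si](C)(C)C)c(C(=O)CC)c3OC(C)(C)C=Cc3c2OC1=O | intermediate
12 | 2-methylpropanoyl chloride | CC(C)C(=O)Cl | starting material
13 | but-1-yne | CCC#C | starting material
14 | 2-methylhept-4-yn-3-one | CCC#CC(=O)C(C)C | intermediate
15 | 2-(trimethylsilyl)ethanol | C[Si](C)(C)CCO | starting material
16 | (4E)-2-methyl-5-[2-(trimethylsilyl)ethoxy]hept-4-en-3-one | CC/C(OCC[Si](C)(C)C)=C\C(=O)C(C)C | intermediate
17 | lithium (4E)-2-methyl-5-[2-(trimethylsilyl)ethoxy]hepta-2,4-dien-3-olate (not isolated) | CC/C(OCC[Si](C)(C)C)=C\C([O-])=C(C)C.[Li+] | intermediate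
18 | (4E)-2-methyl-5-[2-(trimethylsilyl)ethoxy]-3-(trimethylsilyloxy)hepta-2,4-diene | CC/C(OCC[Si](C)(C)C)=C\C(O[Si](C)(C)C)=C(C)C | intermediate
19 | 3-{(4E)-2,2-dimethyl-3-oxo-5-[2-(trimethylsilyl)ethoxy]hept-4-enoyl}-8,8-dimethyl-6-propanoyl-5-(trimethylsilyloxy)-3,4-dihydro-2H,8H-pyrano[2,3-f]chromen-2-one (racemic, not isolated) | CC/C(OCC[Si](C)(C)C)=C\C(=O)C(C)(C)C(=O)C1Cc2c(O[Si](C)(C)C)c(C(=O)CC)c3OC(C)(C)C=Cc3c2OC1=O | intermediate
20 | 3-(2,2-dimethyl-3,5-dioxoheptanoyl)-5-hydroxy-8,8-dimethyl-6-propanoyl-3,4-dihydro-2H,8H-pyrano[2,3-f]chromen-2-one (racemic, present as its tetrabutylammonium enolate, not isolated) | CCC(=O)CC(=O)C(C)(C)C(=O)C1Cc2c(O)c(C(=O)CC)c3OC(C)(C)C=Cc3c2OC1=O | intermediate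
21 | 3,5-dihydroxy-6-[(5,7-dihydroxy-2,2-dimethyl-8-propanoyl-2H-chromen-6-yl)methyl]-4,4-dimethyl-2-propanoylcyclohexa-2,5-dien-1-one (CNP0277188.0) | CCC(=O)C1=C(O)C(C)(C)C(O)=C(Cc2c(O)c3c(c(C(=O)CC)c2O)OC(C)(C)C=C3)C1=O | target

**Step count and risks**

Total steps: 7. Longest linear sequence: 4 steps (steps 1, 2, 3 and 7; the diene branch, steps 4, 5, 6 and 7, is equally long).

Steps most likely to fail:

1. Step 7 (Proposed new method). Three things may go wrong: O-acylation of the silyl enol ether in the first stage, which loses the regiodefinition; incomplete fluoride fragmentation of the 2-(trimethylsilyl)ethyl enol ether, so that the second acylation stalls; and base-induced cleavage at the benzylic malonyl carbon (retro-Michael loss of the arene, or scrambling of the two halves of the methylene-bridged product). The fallback uses known chemistry, sets out from 1 and 4 and comes back to the route at 21. Flopropione 1 is C-methylated twice at one ring carbon with MeI and NaOMe in MeOH (the known dearomatising gem-dimethylation of acylphloroglucinols) to give 3,5-dihydroxy-4,4-dimethyl-2-propanoylcyclohexa-2,5-dien-1-one (propionylfilicinic acid) F1. F1 and chromene 4 are then joined with aqueous formaldehyde in dilute aqueous NaOH at 0 °C (the classical methylene bridging of acylphloroglucinols, in which the filicinic acid unit condenses with formaldehyde and the chromene traps the methylidene trione at its free C6), which should give 21 after separation from the two symmetrical dimers.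

2. Step 2. Formaldehyde may be consumed by double addition (methylene-bridged bis-arene or bis-Meldrum's acid adduct), and the lactone acid may decarboxylate on warming. The fallback sets out from 4 and comes back at 9. Chromene 4 is formylated at C6 under Vilsmeier–Haack conditions (POCl3, DMF, then aqueous hydrolysis) to 5,7-dihydroxy-2,2-dimethyl-8-propanoyl-2H-chromene-6-carbaldehyde F2. Organocatalytic reductive alkylation of Meldrum's acid 5 with F2 (L-proline, Hantzsch ester; Knoevenagel condensation followed by transfer hydrogenation of the arylidene) should give the benzyl Meldrum's acid 8 without any free formaldehyde, and warming to 60 °C lactonises 8 to 9.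

3. Step 1. The pyran ring may close through the para oxygen (poor regioselectivity between the two phenolic oxygens), and a second chromenylation may occur. The fallback sets out from 1 and comes back at 4. The para hydroxyl of 1, the most acidic and the only one not flanking the ketone, is protected with MOMCl (1.0 equiv) and iPr2NEt to give 1-[2,6-dihydroxy-4-(methoxymethoxy)phenyl]propan-1-one F3. Chromenylation of F3 with 2 in pyridine can close only through an oxygen next to the acyl group and should give the single isomer 1-[7-hydroxy-5-(methoxymethoxy)-2,2-dimethyl-2H-chromen-8-yl]propan-1-one F4. HCl in MeOH at 40 °C removes the acetal and returns 4.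

**Further compounds**

F1 | step 7 | 3,5-dihydroxy-4,4-dimethyl-2-propanoylcyclohexa-2,5-dien-1-one (propionylfilicinic acid) | CCC(=O)C1=C(O)C(C)(C)C(O)=CC1=O
F2 | step 2 | 5,7-dihydroxy-2,2-dimethyl-8-propanoyl-2H-chromene-6-carbaldehyde | CCC(=O)c1c(O)c(C=O)c(O)c2C=CC(C)(C)Oc12
F3 | step 1 | 1-[2,6-dihydroxy-4-(methoxymethoxy)phenyl]propan-1-one | CCC(=O)c1c(O)cc(OCOC)cc1O
F4 | step 1 | 1-[7-hydroxy-5-(methoxymethoxy)-2,2-dimethyl-2H-chromen-8-yl]propan-1-one | CCC(=O)c1c(O)cc(OCOC)c2C=CC(C)(C)Oc12
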